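The runs were computed for an exercise; scatter was added.

The constant I wanted first was the one the readings could give: how many monomer units one living chain adds per minute, since a chain's length is that rate run against its growing time.

| flask | free monomer | pre-initiator | impurity | remark | time |
|---|---|---|---|---|---|
| red | 0.20 M (fed, over 3.0 min) | 0.85 mM | 0.77 mM | run made earlier; the fed solution adds 0.10 times the starting volume |  |
| green | 0.20 M (fed, over 3.0 min) | 1.6 mM | 0.77 mM | run made earlier; the fed solution adds 0.10 times the starting volume |  |
| Thursday's | 0.20 M (fed, over 3.0 min) | 0.60 mM | 0.77 mM | the fed solution adds 0.10 times the starting volume | 50 min |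
| Monday's | 0.20 M (fed, over 3.0 min) | 1.0 mM | 0.77 mM | the fed solution adds 0.10 times the starting volume | 50 min |

| run | time / min | monomer in chains / % |
|---|---|---|
| red | 5.00 | 1.4 |
| red | 10.0 | 5.9 |
| red | 15.0 | 11.1 |
| red | 20.0 | 17.3 |
| red | 25.0 | 21.9 |
| green | 2.00 | 0 |
| green | 4.00 | 2.6 |
| green | 8.00 | 17.2 |
| green | 12.0 | 34.3 |
| green | 25.0 | 71.8 |

(each reading ± 0.3 percentage points)

- charges are per starting volume, the dose included; the dosed solution carries all of it
- the average divides the monomer in chains by the number of chains begun, living and dead together
- the earlier runs do not show the number of chains; that part of a forecast is a guess
- percentages count the whole charge, also what has not yet gone in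

- which of the two ends with the longer chains by the average number of monomer units in a chain (chains begun, living or dead) ("neither" if they lie within 10%) (Thursday's / Monday's / neither)
- average number of monomer units in a chain (chains begun, living or dead) at the end, Thursday's
- average number of monomer units in a chain (chains begun, living or dead) at the end, Monday's

I set the times in order, shortest first. The feed took 3.0 min. Green read 0% at 2.00 min and 2.6% at 4.00 min, so as an estimate I let growth start at 4.00 min, a lag longer than the feed. After that, uptake looked pseudo-first-order. The logarithm of the monomer left fell by 0.0651 min⁻¹ in green and 0.0130 min⁻¹ in red, which read as monomer lives of 15.4 min and 77.2 min. The asked 50 min was longer than green's life and shorter than red's.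

The chains themselves were not shown, so I guessed that green kept its surplus of pre-initiator over impurity, 0.830 mM. Green's slope times its charge of monomer per chain gave 15.7 min⁻¹, the growth rate per chain, in units per minute. By my reckoning, with charge and temperature held, length is this rate over the slope, times the fraction of monomer taken. While that fraction is small the slope cancels, and length is simply the rate times the growing time.

Over 46.0 min that product is 721, and I put Thursday's near it. For Monday's, a straight line between red and green gave a slope of 0.0234 min⁻¹, hence a length of 442. So I chose Thursday's.

The forecast differed from my reckoning: Monday's, with 5 for Thursday's and 130 for Monday's, on the ground that “Thursday's lies below the threshold”.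

The flask gave Thursday's: 615 for Thursday's and 458 for Monday's.

    free monomer + living end → monomer in chains + living end, rate k1*[living end]*[free monomer] (k = 87.2 M⁻¹ min⁻¹)
    initiator + impurity → spent initiator (k = 29100 M⁻¹ min⁻¹)
    free monomer + initiator → living end + monomer in chains (k = 14.5 M⁻¹ min⁻¹)
    pre-initiator → initiator (k = 0.291 min⁻¹)

Monday's ended shorter than Thursday's because of its larger charge of pre-initiator: with that difference taken away, so that Monday's flask holds Thursday's charge of pre-initiator, the average is 615. At 50 min, Monday's held 2.36 × 10⁻⁴ M of living ends against 7.44 × 10⁻⁵ M in Thursday's, and these shared the monomer. With the 74.8% of free monomer left in Thursday's, the growth rate per chain gives Thursday's a length of 627.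

For Monday's flask left until 80 min, the same rate and slope give 558; the computed average is 602.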